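**Remark on the structure:** the target has no stereocentre and no stereogenic double bond (the prenyl alkene carries two identical methyl groups). It is achiral, so "single enantiomer" means the compound itself and no stereocontrol is needed.

## Analysis of the target

- The target (14, C22H24O7) is an unsymmetrical diaryl ether. Ring B is the benzoic acid ring: C1 (CO2H), C2 (OH), C3 (prenyl), C4–H, C5–H, C6 (bridging oxygen O6). Ring A is the benzyl acetate ring: C1′ (bridging oxygen), C2′ (OH), C3′–H, C4′ (CH3), C5′–H, C6′ (CH2OAc). These locants are used for the atoms of all intermediates, whatever the locants in their systematic names.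
- The hardest bond is O6–C1′. It lies between three ortho substituents (CO2H on C1, OH on C2′, CH2OAc on C6′) and joins two electron-rich rings, which are poor partners for intermolecular SNAr or Ullmann coupling.
- Ring B carries four contiguous substituents (C6, C1, C2, C3). The prenyl group must go to C3 only, not to C5, to oxygen or to ring A.
- Sensitive groups: the ortho-prenylphenol (acid gives a chroman, peracids epoxidise it, hydrogenation saturates it), the primary benzylic acetate (hydroxide, alkoxide), and the 2,6-dioxygenated benzoic acid (decarboxylation when heated in acid).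
- The product has three free acidic OH groups next to an acetate, so the end-game cannot use a deprotection harsher than the acetate tolerates.
- The feature the route exploits is the triad C1(CO2H)–C6–O6–C1′ with a free OH on C2′. A 2-aryloxybenzoic acid is the Smiles isomer of an aryl 2-hydroxybenzoate, with ring A moved from O6 to the carboxyl oxygen. The C2′–OH ortho to the ipso carbon is the Baeyer–Villiger descendant of the formyl group that such an ipso substitution needs as activator. The O2–H/C3-prenyl pair is a Claisen retron.

## Retrosynthetic reasoning

**14 ⇒ 13 (C3–prenyl bond, O2–H).** The prenyl group is returned to O2 as a 1,1-dimethylallyl ether (13) by a retro-Claisen step. A [3,3] shift can only deliver to C3, because C1 bears the carboxyl group. This removes all O/C and ortho/para ambiguity and frees O2–H without a deprotection. The forward step must be thermal and free of strong acid.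

**13 ⇒ 12 (alkene from alkyne).** The tert-allyl ether is traced to the tertiary propargyl ether 12 by semi-hydrogenation. The latent prenyl group is carried as the alkyne because it is inert to the peracid of the preceding forward step, and its ether is far more stable to acid than the tert-allyl ether.

**12 ⇒ 10 (C2′–O bond).** The C2′ hydroxyl is traced to a formyl group by a Baeyer–Villiger aryl shift from carbon to oxygen. The oxygen is deliberately not carried through the key step: an oxygen donor ortho to C1′ would deactivate ipso substitution, whereas the formyl group activates it.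

**10 ⇒ 8 (key disconnection, O6–C1′).** The bridge is cut by moving ring A back from O6 to the carboxyl oxygen, which gives the aryl ester (depside) 8. In 8 the nucleophile O6 and the electrophile C1′ are held across the ester, so the hindered ether forms through a six-membered spiro transition state with carboxylate as leaving group. The forward reaction also releases the CO2H free. Only O6 can react, because O2 carries the propargyl group. The forward step must make ipso attack faster than ester cleavage.

**8 ⇒ 7 + 3 (acyl C–O bond).** The ester is split into the 2-hydroxybenzoic acid 7 and the chelated phenol 3, two halves of similar size. A carbodiimide esterification must acylate the phenol of 3 and leave the chelated OH of 7 alone.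

**7 ⇒ 6 ⇒ 4 + 5.** Acid 7 comes from hydrolysis of the ketal-lactone 6, and 6 from O-alkylation of commercial 4 with the propargylic chloride 5. The acetonide of 4 ties up the carboxyl group and one phenolic oxygen, so the other oxygen (future O2) is alkylated alone.

**3 ⇒ 2 ⇒ 1.** The acetate is put on the primary alcohol of 2 chemoselectively. Aldehyde 2 comes from mono-oxidation of the symmetrical diol 1. One arm of 1 becomes the activator and later the C2′ hydroxyl; the other becomes the acetoxymethyl group.

## Alternatives that were turned down

**Alternative 1:** the textbook route cuts O–C1′ intermolecularly. Phenol 4 would displace fluoride from 3-(allyloxy)-2-fluoro-5-methylbenzaldehyde A1 by SNAr to give diaryl ether A2; the Ullmann variant uses a ring-B aryl halide. It was turned down for three reasons.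
- A1 is not commercial and costs several steps.
- A chelated, weakly nucleophilic phenoxide must attack a carbon flanked by two ortho groups, which calls for forcing conditions.
- In A2 the ring-B oxygens are the wrong way round: the ketal oxygen must become the free O2–H next to the prenyl group. That means ketal opening, re-protection of the acid, O-propargylation, reduction, Claisen, aldehyde reduction, acetylation and two deprotections. The total is about twelve steps with four protecting-group operations, and no hydroxide or alkoxide step is allowed once the acetate is in place.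

**Alternative 2:** the biomimetic route forms the bridge by oxidative dearomatisation. Benzophenone A3 would be oxidised to the spiro-cyclohexadienone A4, and hydroxide would then cleave the C(=O)–C(spiro) bond by a retro-Claisen step to give the target directly. It was turned down for three reasons.
- A3, a tetra-ortho-substituted benzophenone, is harder to make than the target, and its central C–C bond is built only to be broken.
- Nothing in A3 decides which ring-B hydroxyl (O2 or O6) closes the furanone, or which ring is oxidised.
- The prenyl alkene and the ortho-quinol ether A4 (prone to Diels–Alder dimerisation) are exposed to the oxidant.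

**Alternative 3:** an aryne three-component coupling would form O6–C6 and C1–CO2H at once. The phenoxide of the protected ring-A phenol A6 would add to the aryne released from A5, and the aryl anion at C1 would be trapped by CO2 to give acid A7. It was turned down for three reasons.
- A phenoxide adduct has no ammonium-type zwitterion to hold the aryl anion, so protonation should outrun carboxylation.
- Ring A can carry neither its formyl group (the aryl anion would add to it) nor the acetate (the phenoxide would expel it), so three protecting groups are needed.
- The methyl ether of A7 must later be cleaved with a boron halide and the prenyl group installed in three further steps, which the acetate and the prenyl group tolerate poorly.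

Key step: step 6

## Route

Step 1
Reactants: 1 2,6-bis(hydroxymethyl)-4-methylphenol
Product: 2 2-hydroxy-3-(hydroxymethyl)-5-methylbenzaldehyde
Conditions: activated MnO2 (ca. 5 equiv), CHCl3, rt
Reagents that add atoms: none
Why: Heterogeneous MnO2 oxidation of a benzylic alcohol; with a limited oxidant charge it should stop largely at the mono-aldehyde, because the first formyl group chelates the phenol and makes the ring electron-poorer, which slows oxidation of the second arm.

Step 2
Reactants: 2 2-hydroxy-3-(hydroxymethyl)-5-methylbenzaldehyde
Product: 3 (3-formyl-2-hydroxy-5-methylphenyl)methyl acetate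
Conditions: vinyl acetate (3 equiv), immobilised Candida antarctica lipase B, MTBE, 35 °C
Reagents that add atoms: vinyl acetate, C=COC(C)=O
Why: Lipase-catalysed irreversible transesterification acylates primary alcohols but not phenols, so only the benzylic OH should be acetylated, under neutral conditions that cannot make the ortho-hydroxybenzyl acetate lose acetate.

Step 3
Reactants: 4 5-hydroxy-2,2-dimethyl-4H-1,3-benzodioxin-4-one; 5 3-chloro-3-methylbut-1-yne
Product: 6 2,2-dimethyl-5-[(2-methylbut-3-yn-2-yl)oxy]-4H-1,3-benzodioxin-4-one
Conditions: 5 (1.5 equiv), CuCl2·2H2O (1 mol%), DBU (1.5 equiv), MeCN, 0 °C → rt, N2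
Reagents that add atoms: none
Why: Copper-catalysed propargylic etherification of a phenol with a tertiary propargylic chloride; the acetonide of 4 has already differentiated the two ring-B oxygens, so the ether is placed only on the future O2.

Step 4
Reactants: 6 2,2-dimethyl-5-[(2-methylbut-3-yn-2-yl)oxy]-4H-1,3-benzodioxin-4-one
Product: 7 2-hydroxy-6-[(2-methylbut-3-yn-2-yl)oxy]benzoic acid
Conditions: KOH (4 equiv), DMSO–H2O, 60 °C; then cold 1 M HCl to pH 2–3
Reagents that add atoms: potassium hydroxide, [K+].[OH-]
Why: Saponification of the ketal-lactone (acyl substitution, then loss of acetone from the hemiketal) frees the carboxylic acid and the O6 phenol together; the quaternary propargyl ether cannot isomerise and is stable to base and to brief dilute acid.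

Step 5
Reactants: 7 2-hydroxy-6-[(2-methylbut-3-yn-2-yl)oxy]benzoic acid; 3 (3-formyl-2-hydroxy-5-methylphenyl)methyl acetate
Product: 8 2-(acetoxymethyl)-6-formyl-4-methylphenyl 2-hydroxy-6-[(2-methylbut-3-yn-2-yl)oxy]benzoate
Conditions: DCC (1.1 equiv), DMAP (5 mol%), CH2Cl2, 0 °C → rt
Reagents that add atoms: none
Why: Steglich-type carbodiimide esterification; depsides are made this way from 2-hydroxybenzoic acids, whose chelated ortho-OH stays unacylated, and the near-neutral medium should keep the phenol of 3 from expelling its benzylic acetate.

Step 6
Reactants: 8 2-(acetoxymethyl)-6-formyl-4-methylphenyl 2-hydroxy-6-[(2-methylbut-3-yn-2-yl)oxy]benzoate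
Product: 10 2-[2-(acetoxymethyl)-6-formyl-4-methylphenoxy]-6-[(2-methylbut-3-yn-2-yl)oxy]benzoic acid, via spiro Meisenheimer adduct 9 (not isolated)
Conditions: K2CO3 (2 equiv), dry DMSO (0.05 M), rt → 60 °C, N2; then cold dilute HCl to pH 3
Reagents that add atoms: none
Why: Carbonate deprotonates the only free phenol of 8 (O6–H), and the phenoxide adds ipso to C1′ of ring A, whose ortho-formyl group on C2′ takes up the charge as a dienolate in the spiro σ-adduct 9; collapse of 9 breaks the C1′–O(acyl) bond and expels the carboxylate, the better leaving group by about five pKa units, so the O→O aryl shift is irreversible. The closest known reaction type is the Smiles rearrangement of depsides (aryl 2-hydroxybenzoates whose migrating ring carries an ortho-formyl or ester group) to 2-aryloxybenzoic acids with carbonate in DMSO. No ring of the product is closed; the transient six-membered 1,3-dioxin-4-one ring of 9 forms by 6-exo-trig ipso addition after the ester rotates into its s-cis form. No stereocentre is created, since the spiro carbon of 9 is transient and racemic. Three selectivities are needed: which ring-B oxygen takes ring A, secured because O2 is blocked as the propargyl ether; ipso substitution over ester cleavage, secured by anhydrous conditions, dilution and the doubly ortho-substituted benzoate carbonyl; and survival of the benzylic acetate, secured because the ring-A oxygen is acylated or arylated throughout, so no ortho-quinone methide can form. The step should form the tri-ortho-substituted diaryl ether and free the carboxylic acid in one operation.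

Step 7
Reactants: 10 2-[2-(acetoxymethyl)-6-formyl-4-methylphenoxy]-6-[(2-methylbut-3-yn-2-yl)oxy]benzoic acid
Product: 12 2-[2-(acetoxymethyl)-6-hydroxy-4-methylphenoxy]-6-[(2-methylbut-3-yn-2-yl)oxy]benzoic acid, via aryl formate 11 (not isolated)
Conditions: mCPBA (1.3 equiv), CH2Cl2, 0 °C → rt; then Et3N (3 equiv), MeOH, rt; acidify to pH 3
Reagents that add atoms: mCPBA (3-chloroperoxybenzoic acid), O=C(OO)c1cccc(Cl)c1
Why: Baeyer–Villiger oxidation of an ortho-aryloxybenzaldehyde proceeds with aryl migration to the aryl formate 11, which is methanolysed far faster than the alkyl acetate; the terminal alkyne, the diaryl ether and the carboxylic acid are inert to the peracid.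

Step 8
Reactants: 12 2-[2-(acetoxymethyl)-6-hydroxy-4-methylphenoxy]-6-[(2-methylbut-3-yn-2-yl)oxy]benzoic acid
Product: 14 6-[2-(acetoxymethyl)-6-hydroxy-4-methylphenoxy]-2-hydroxy-3-(3-methylbut-2-en-1-yl)benzoic acid (7-O-acetylsecopenicillide C), via tert-allyl ether 13 (not isolated)
Conditions: H2 (1 atm), Lindlar catalyst, quinoline, toluene, rt; filter; then Et3N (2 equiv), 105 °C; cold citric acid work-up (pH 4)
Reagents that add atoms: none
Why: Semi-hydrogenation of the terminal alkyne on lead-poisoned palladium gives the 1,1-dimethylallyl ether 13, which on heating undergoes the aromatic Claisen rearrangement ([3,3], chair) to the only free ortho position C3, giving the C3 prenyl group and the free O2–H; the acid is held as its triethylammonium salt so that neither the tert-allyl ether nor the ortho-prenylphenol meets a strong acid.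

## Compound list

1 | 2,6-bis(hydroxymethyl)-4-methylphenol | Cc1cc(CO)c(O)c(CO)c1 | starting material
2 | 2-hydroxy-3-(hydroxymethyl)-5-methylbenzaldehyde | Cc1cc(CO)c(O)c(C=O)c1 | intermediate
3 | (3-formyl-2-hydroxy-5-methylphenyl)methyl acetate | CC(=O)OCc1cc(C)cc(C=O)c1O | intermediate
4 | 5-hydroxy-2,2-dimethyl-4H-1,3-benzodioxin-4-one | CC1(C)OC(=O)c2c(O)cccc2O1 | starting material
5 | 3-chloro-3-methylbut-1-yne | CC(C)(Cl)C#C | starting material
6 | 2,2-dimethyl-5-[(2-methylbut-3-yn-2-yl)oxy]-4H-1,3-benzodioxin-4-one | CC1(C)OC(=O)c2c(OC(C)(C)C#C)cccc2O1 | intermediate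
7 | 2-hydroxy-6-[(2-methylbut-3-yn-2-yl)oxy]benzoic acid | C#CC(C)(C)Oc1cccc(O)c1C(=O)O | intermediate
8 | 2-(acetoxymethyl)-6-formyl-4-methylphenyl 2-hydroxy-6-[(2-methylbut-3-yn-2-yl)oxy]benzoate | CC(=O)OCc1cc(C)cc(C=O)c1OC(=O)c1c(O)cccc1OC(C)(C)C#C | intermediate
9 | spiro Meisenheimer adduct: potassium salt of 2′-(acetoxymethyl)-4′-methyl-5-[(2-methylbut-3-yn-2-yl)oxy]-6′-(oxidomethylidene)spiro[1,3-benzodioxine-2,1′-cyclohexa-2′,4′-dien]-4-one (racemic, transient) | [K+].[O-]C=C1C=C(C)C=C(COC(C)=O)C12OC(=O)c1c(O2)cccc1OC(C)(C)C#C | intermediate (not isolated)
10 | 2-[2-(acetoxymethyl)-6-formyl-4-methylphenoxy]-6-[(2-methylbut-3-yn-2-yl)oxy]benzoic acid | CC(=O)OCc1cc(C)cc(C=O)c1Oc1cccc(OC(C)(C)C#C)c1C(=O)O | intermediate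
11 | 2-[2-(acetoxymethyl)-6-(formyloxy)-4-methylphenoxy]-6-[(2-methylbut-3-yn-2-yl)oxy]benzoic acid | CC(=O)OCc1cc(C)cc(OC=O)c1Oc1cccc(OC(C)(C)C#C)c1C(=O)O | intermediate (not isolated)
12 | 2-[2-(acetoxymethyl)-6-hydroxy-4-methylphenoxy]-6-[(2-methylbut-3-yn-2-yl)oxy]benzoic acid | CC(=O)OCc1cc(C)cc(O)c1Oc1cccc(OC(C)(C)C#C)c1C(=O)O | intermediate
13 | 2-[2-(acetoxymethyl)-6-hydroxy-4-methylphenoxy]-6-[(2-methylbut-3-en-2-yl)oxy]benzoic acid | CC(=O)OCc1cc(C)cc(O)c1Oc1cccc(OC(C)(C)C=C)c1C(=O)O | intermediate (not isolated)
14 | 6-[2-(acetoxymethyl)-6-hydroxy-4-methylphenoxy]-2-hydroxy-3-(3-methylbut-2-en-1-yl)benzoic acid (7-O-acetylsecopenicillide C) | CC(=O)OCc1cc(C)cc(O)c1Oc1ccc(CC=C(C)C)c(O)c1C(=O)O | target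

## Step count and least certain steps

Total: 8 steps. Longest linear sequence: 6 steps (4 → 14 by steps 3–8, or equally 1 → 14 by steps 1, 2, 5–8). No protecting group is used.

**Step 6 (key step).** The ipso addition may be slow, because C1′ is activated by one formyl group only and is flanked by two ortho substituents. Intermolecular acyl transfer or cleavage of the aryl ester by traces of water could then take over, and a released ring-A phenoxide would lose its acetate. The fallback uses a migrating ring with two activators and sets out from 7. Acid 7 would be esterified (DCC, DMAP) with commercial 2-hydroxy-5-methylbenzene-1,3-dicarbaldehyde F1 to give 2,6-diformyl-4-methylphenyl 2-hydroxy-6-[(2-methylbut-3-yn-2-yl)oxy]benzoate F2, whose ipso carbon lies between two formyl groups. The same carbonate/DMSO treatment at room temperature should give 2-(2,6-diformyl-4-methylphenoxy)-6-[(2-methylbut-3-yn-2-yl)oxy]benzoic acid F3. Mono-reduction with NaBH4 (0.3 equiv, −20 °C) should favour 2-[2-formyl-6-(hydroxymethyl)-4-methylphenoxy]-6-[(2-methylbut-3-yn-2-yl)oxy]benzoic acid F4, because the second formyl group activates the first and is lost as an activator once the first is reduced. Acetylation of F4 (Ac2O, pyridine, 0 °C) comes back to the route at 10.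

**Step 5.** The carbodiimide coupling may suffer from slow acylation of the hindered, chelated phenol of 3, which leads to N-acylurea formation or self-acylation of 7 through its own phenol. DMAP may also deprotonate 3 enough to start loss of acetate. The fallback avoids the free acid and the base and sets out from 6 and 3. Irradiation of 6 at about 300 nm in CH2Cl2 in the presence of 3 should release acetone and the quinoketene 6-(oxomethylidene)-5-[(2-methylbut-3-yn-2-yl)oxy]cyclohexa-2,4-dien-1-one F5. The phenol of 3 captures F5 under neutral conditions and gives 8 directly, where the fallback comes back to the route; step 4 is then not needed.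

**Step 8.** Three things may go wrong:
- over-reduction of the new alkene to the saturated ether;
- ionisation of the tert-allyl ether assisted by the neighbouring carboxyl group, with loss of the C5 unit;
- on prolonged heating, attack at C1 with decarboxylation or cyclisation of the ortho-prenylphenol to a chroman.

The fallback masks the acid before the rearrangement and sets out from 12. Allyl bromide and KHCO3 in DMF should alkylate only the carboxylate and give allyl 2-[2-(acetoxymethyl)-6-hydroxy-4-methylphenoxy]-6-[(2-methylbut-3-yn-2-yl)oxy]benzoate F6. Lindlar semi-hydrogenation gives allyl 2-[2-(acetoxymethyl)-6-hydroxy-4-methylphenoxy]-6-[(2-methylbut-3-en-2-yl)oxy]benzoate F7. Heating the neutral ester in toluene at 110 °C gives allyl 6-[2-(acetoxymethyl)-6-hydroxy-4-methylphenoxy]-2-hydroxy-3-(3-methylbut-2-en-1-yl)benzoate F8. Pd(PPh3)4 with morpholine in THF at room temperature removes the allyl ester without touching the acetate or the prenyl group and comes back to the route at 14.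

**Step 2.** The lipase may accept the ortho-flanked benzylic alcohol only slowly, and long reaction times invite acetyl transfer to the phenol. The fallback sets out from 2 and uses acid-catalysed esterification in acetic acid (AcOH, cat. TsOH, 60 °C). Phenols do not esterify under these conditions, and the ring of 2 has no free ortho or para position for self-condensation, so only the benzylic OH should be acetylated. It comes back to the route at 3 and makes no new compound (F0).

## Further compounds

F1 | step 6 | 2-hydroxy-5-methylbenzene-1,3-dicarbaldehyde | Cc1cc(C=O)c(O)c(C=O)c1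
F2 | step 6 | 2,6-diformyl-4-methylphenyl 2-hydroxy-6-[(2-methylbut-3-yn-2-yl)oxy]benzoate | Cc1cc(C=O)c(OC(=O)c2c(O)cccc2OC(C)(C)C#C)c(C=O)c1
F3 | step 6 | 2-(2,6-diformyl-4-methylphenoxy)-6-[(2-methylbut-3-yn-2-yl)oxy]benzoic acid | Cc1cc(C=O)c(Oc2cccc(OC(C)(C)C#C)c2C(=O)O)c(C=O)c1
F4 | step 6 | 2-[2-formyl-6-(hydroxymethyl)-4-methylphenoxy]-6-[(2-methylbut-3-yn-2-yl)oxy]benzoic acid | Cc1cc(CO)c(Oc2cccc(OC(C)(C)C#C)c2C(=O)O)c(C=O)c1
F5 | step 5 | 6-(oxomethylidene)-5-[(2-methylbut-3-yn-2-yl)oxy]cyclohexa-2,4-dien-1-one (quinoketene) | O=C=C1C(=O)C=CC=C1OC(C)(C)C#C
F6 | step 8 | allyl 2-[2-(acetoxymethyl)-6-hydroxy-4-methylphenoxy]-6-[(2-methylbut-3-yn-2-yl)oxy]benzoate | CC(=O)OCc1cc(C)cc(O)c1Oc1cccc(OC(C)(C)C#C)c1C(=O)OCC=C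
F7 | step 8 | allyl 2-[2-(acetoxymethyl)-6-hydroxy-4-methylphenoxy]-6-[(2-methylbut-3-en-2-yl)oxy]benzoate | CC(=O)OCc1cc(C)cc(O)c1Oc1cccc(OC(C)(C)C=C)c1C(=O)OCC=C
F8 | step 8 | allyl 6-[2-(acetoxymethyl)-6-hydroxy-4-methylphenoxy]-2-hydroxy-3-(3-methylbut-2-en-1-yl)benzoate | CC(=O)OCc1cc(C)cc(O)c1Oc1ccc(CC=C(C)C)c(O)c1C(=O)OCC=C
F0 | step 2 | none | none
A1 | alternative 1 | 3-(allyloxy)-2-fluoro-5-methylbenzaldehyde | C=CCOc1cc(C)cc(C=O)c1F
A2 | alternative 1 | 5-[2-(allyloxy)-6-formyl-4-methylphenoxy]-2,2-dimethyl-4H-1,3-benzodioxin-4-one | CC1(C)OC(=O)c2c(Oc3c(C=O)cc(C)cc3OCC=C)cccc2O1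
A3 | alternative 2 | [2-(acetoxymethyl)-6-hydroxy-4-methylphenyl][2,6-dihydroxy-3-(3-methylbut-2-en-1-yl)phenyl]methanone | CC(=O)OCc1cc(C)cc(O)c1C(=O)c1c(O)ccc(CC=C(C)C)c1O
A4 | alternative 2 | 6′-(acetoxymethyl)-4-hydroxy-4′-methyl-5-(3-methylbut-2-en-1-yl)spiro[1-benzofuran-2,1′-cyclohexa-3′,5′-diene]-2′,3-dione (racemic) | CC(=O)OCC1=CC(C)=CC(=O)C12Oc1ccc(CC=C(C)C)c(O)c1C2=O
A5 | alternative 3 | 3-methoxy-2-(trimethylsilyl)phenyl trifluoromethanesulfonate | COc1cccc(OS(=O)(=O)C(F)(F)F)c1[Si](C)(C)C
A6 | alternative 3 | 2-(allyloxy)-6-{[(tert-butyldimethylsilyl)oxy]methyl}-4-methylphenol | C=CCOc1cc(C)cc(CO[Si](C)(C)C(C)(C)C)c1O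
A7 | alternative 3 | 2-[2-(allyloxy)-6-{[(tert-butyldimethylsilyl)oxy]methyl}-4-methylphenoxy]-6-methoxybenzoic acid | COc1cccc(Oc2c(CO[Si](C)(C)C(C)(C)C)cc(C)cc2OCC=C)c1C(=O)O
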